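**Beyond the readings.** I cannot read the flask of 38 mM Z at 3.0 h from the two earlier runs, since both stop at 120 min. I have to carry a clock across that gap and keep a ledger of Z.

| flask | Z | remark | time |
|---|---|---|---|
| dawn | 25 mM | run made earlier |  |
| midnight | 57 mM | run made earlier |  |
| flask | 38 mM |  | 3.0 h |

- dawn (time / min: D / %, Q / %, Z / %): 8.00: 7, 2, 95; 20.0: 13, 0, 86; 40.0: 24, 2, 71; 60.0: 30, 1, 61; 80.0: 37, 2, 54; 120: 46, 5, 43
- midnight (time / min: D / %, Q / %, Z / %): 8.00: 7, 1, 95; 20.0: 15, 0, 85; 40.0: 20, 1, 75; 60.0: 31, 1, 64; 80.0: 38, 3, 58; 120: 46, 3, 41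

(each reading ± 1.5 percentage points)

- the numbers in the tables scatter by 1.5 percentage points (one standard deviation)

1. concentration of D at 3.0 h, in mM
2. concentration of Q at 3.0 h, in mM
3. concentration of Z at 3.0 h, in mM

**The clock.** The midnight run holds twice the charge of the dawn run, yet at 120 min Z stands at 41% there and at 43% in the dawn run, a gap near the scatter of 1.5 percentage points. So I read one time for both runs: from those readings, Z falls to half of what it was in 95.9 min. That is my halving time, the apparent first-order half-life.

**Entry Z.** In the flask, 3.0 h is 1.88 halving times, so by my reckoning 27.2% of the charge remains, which makes c(Z) 10.3 mM. Hence, by that reckoning, 27.7 mM has left Z.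

**Other entries.** At 120 min the dawn run books D at 46% and Q at 5%, and with Z that leaves 6 points unentered. The midnight run leaves 10 points. So these readings, with their scatter, book the loss from Z to D, to Q and to an open entry that no column names, and there my books stop.

**The forecast.** Its ground for Z is that “the loss looks first order”. It gives c(D) 21 mM (19.3 mM to 23 mM), c(Q) 2.7 mM (1.5 mM to 4.2 mM) and c(Z) 10.6 mM (9.2 mM to 12.2 mM). Its c(Z) stands a little above mine.

**The result.** The flask gives c(D) 19.5 mM, c(Q) 2.12 mM and c(Z) 12.2 mM. D and Z fall within tolerance, while the forecast's Q is too high by a factor of 1.27.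

    Z ⇌ D (K = 3.10, k = 0.439 h⁻¹)
    D ⇌ J (K = 1.25, k = 0.0256 h⁻¹)
    J ⇌ Z (k = 0.0138 h⁻¹)
    D → Q (k = 0.0528 h⁻¹)

In the flask the open entry is J, at 11.1% of the charge at 3.00 h, beside Z 32.0%, D 51.3% and Q 5.59%, and there the books close. Taken as one average over that span, the halving time of Z in the flask comes to 109 min, longer than my 95.9 min, and the flask holds more Z than my 10.3 mM.

**A second flask.** The same charge read at 80 min, a time inside the span of the readings, gets from my halving time 56.1% of Z, or 21.3 mM. The computed flask holds 55.2%, or 21.0 mM.

(All runs stem from a simulated flask on assumed constants, noise included.)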